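## The problem

The target is a ten-membered carbocycle (C1–C10) fused at C6–C7 to a butenolide (O–C6, C7=C11, C12=O). C11 carries an acetoxymethyl group (C13) and O8 carries a (2S)-2-methyloxirane-2-carboxylate. There are seven stereocentres: C8 and C6, whose oxygens are 1,3-syn across the sp2 carbon C7; the cis-epoxide at C4/C5 (from a Z olefin); the trans-epoxide at C1/C10 (from an E olefin); and the quaternary carbon of the ester. C8 and C6 have no stereocentre beside them and must be set by reagent control. Once they and the flat butenolide are in place they fix the ring conformation, which is the only handle on the faces of the two ring olefins; the ester stereocentre can be bought. Three epoxides (acid, nucleophiles), the C13 acetate (lost through the furanolate when base removes H-6), the epimerisable C6–H and the acid-sensitive E,Z-1,5-diene forbid rough treatment, so the ring epoxides must come last and under neutral conditions. The two oxygenated carbons on C11 become different (lactone carbonyl C12, acetoxymethyl C13) only through their position relative to C6. The feature that opens the key step is that C9–C10(C14)–C1–C2 and C3–C4(C15)–C5–C6 are two isoprene units joined head to tail, C7–C8 is a two-carbon unit bearing the C11 branch, and the skeleton needs one E (C1=C10) and one Z (C4=C5) olefin. This is the pattern left by a nickel-mediated union of two dienes and one alkyne.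

## Retrosynthesis

**22 ⇒ 20 (through 21).** The four epoxide C–O bonds at C1/C10 and C4/C5 are cut first. Epoxidising earlier would expose the epoxides to chromium oxidant and fluoride and would leave face selection to a ring without the butenolide. Diene lactone 20 has three stereocentres instead of seven. The forward step must take the two electron-rich ring olefins, leave the electron-poor C7=C11 alone, and attack the outer face of one ring conformer; 21 is the 1(10)-monoepoxide on the way.

**20 ⇒ 19 ⇒ 17.** The acetate is removed and the lactone is traced to triol 17 by a change of oxidation state at C12. The two hydroxymethyl groups on C11 are the same until one of them lies cis to the C6 hydroxyl. Only that one can close a lactol (18) after oxidation to the aldehyde, so the ring itself decides which carbon becomes C12. The oxidant must prefer primary over secondary alcohols and stop before C13 is attacked.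

**17 ⇒ 16 ⇒ 15.** The two primary silyl ethers are restored and the C6 carbinol is traced to ketone 15. A ketone at C6 lets a chiral reagent set the configuration; no neighbouring group could direct it without also needing a free O8.

**15 ⇒ 14.** The C6 carbonyl and the C7=C11 bond are traced to a tertiary C11 alcohol flanked by a C6=C7 olefin, through an oxidative 1,3-transposition. Direct oxidation of the doubly allylic C6 methylene was set aside: no reagent tells three olefins apart, and pentadienyl intermediates are captured at their ends. The relay from C11 is position-specific, and because both C11 arms are alike the new tetrasubstituted olefin has no geometry to control.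

**14 ⇒ 11 + 13 (13 ⇐ 12).** The C8 ester bond is cut. Putting the final acyl group on early makes it the protecting group of O8 during the chromium step; everything after it is neutral or buffered. Acid 13 comes from commercial ester 12.

**11 ⇒ 10 ⇒ 9 ⇒ 8 ⇒ 7.** C8 is traced through achiral dienone 10, so that a CBS reduction sets it. Diol 9 comes from epoxide 8 by base-induced isomerisation, which moves the olefin from C7=C8 to C6=C7 and leaves the oxygen on C8. Epoxide 8 comes from triene alcohol 7 by hydroxyl-directed epoxidation: the tertiary C11 hydroxyl singles out C7=C8 among three trisubstituted olefins. The C11 carbinol therefore serves twice, first as director, then as the oxygen donor for C6 (its oxygen ends as the lactone ring oxygen).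

**7 ⇒ 6 ⇒ 4 + two 5.** C2–C3, C6–C7 and C8–C9 are cut together. The precursors are isoprene and one small alkyne; no other cut reaches material this simple. The forward step must give head-to-tail diene linkage, the branch on C7 next to C6, E at C1=C10 and Z at C4=C5. The hydroxyl is silylated (6) because protic groups divert bis-allyl nickel intermediates.

**4 ⇒ 3 ⇒ 1 + 2.** The alkyne is ethynylmagnesium bromide added to a protected dihydroxyacetone. The symmetric C11 is kept on purpose.

## Roads not taken

**Alternative 1: hetero-Pauson–Khand closure of both rings.** The cut is C6–C7, C11–C12 and C12–O. Forward, Mo(CO)6 (zerovalent molybdenum) with DMSO under CO would join the C7≡C11 alkyne, the C6 aldehyde and CO in the open-chain precursor of A1 to give A1.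
- Merits: carbocycle and butenolide form in one step. The C6–O bond, the C12 carbonyl, C7=C11 and a differentiated C13 arrive together; these are the functions that steps 5–14 of the chosen route build one by one. C8 and the 4,5-epoxide can be set on an open chain.
- Weak points: the reaction is known where a short tether holds alkyne and carbonyl together for five- or six-membered rings. A ten-membered closure through a metallacycle has no counterpart. C6 would be set under remote control. The α-epoxy aldehyde would have to survive the heat that Mo(CO)6 needs.
- Comparison: A1 is closer to the target than 6 and its endgame would be shorter and safer. Against that, the chosen plan has a ring-forming step with a direct mechanistic parent, bulk precursors, and a test of the key step after three steps instead of after a long linear sequence.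

**Alternative 2: anionic oxy-Cope ring expansion.** A [3,3] shift forms C2–C3 and cleaves C5–C10. Forward, the potassium alkoxide (KH, 18-crown-6) of the six-membered precursor of A2 rearranges and the enolate is trapped with Me3SiCl to give A2.
- Merits: this is the best-precedented entry to germacrane rings. The chair transition state gives E at C1=C10. C6, C7 and C8 come from the chiral pool with absolute configuration assured.
- Weak points: A2 has C7 as an sp3 carbon with an isopropenyl group, so C12 and C13 must both be oxidised and C7=C11 introduced. C4=C5 arrives as an enol ether of a C5 ketone, so the Z olefin must be rebuilt and the C5 oxygen removed. The precursor with three contiguous stereocentres and a quaternary C10 is long to make.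
- Comparison: in certainty of ring formation and of absolute configuration this road is better. The chosen plan sets against it direct delivery of the 4Z olefin and of the correctly branched, oxygenated C11, and far fewer steps before the ring.

**Alternative 3: B-alkyl Suzuki–Miyaura macrocyclisation at C3–C4.** Forward, 9-BBN adds to the terminal C2=C3 olefin of the open-chain precursor of A3. PdCl2(dppf) (divalent palladium precatalyst, zerovalent palladium in the cycle) with Cs2CO3 then couples the C3 borane with the Z-vinyl iodide at C4 to give A3.
- Merits: the coupling is stereoretentive, so the Z olefin is secured in the vinyl iodide. The butenolide, C6, C8 and C13 are already in place. A3 is close to compound 19, so neither the C6 oxygen nor the C12/C13 distinction has to be solved on the ring. The reaction type is known for macrocycles.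
- Weak points: a strained ten-membered ring with an E olefin invites dimerisation. Cs2CO3 threatens the C6–H of the butenolide and the allylic C13 silyl ether. The open-chain precursor needs a long linear synthesis.
- Comparison: in olefin-geometry control and in endgame length this road is better than the chosen one. The chosen plan sets against it a ring made in three steps from isoprene with full atom economy.

Key step: step 3

Remarks:
- Atom numbers are germacrane numbers (ring C1–C10, C11–C13 on C7, C14 on C10, C15 on C4); TBS = tert-butyldimethylsilyl.
- The alkyne-derived C7=C8 bond of 6 is cis within the ring; by the sequence rules it is E, because C11 outranks C6.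
- Ketone 1 and ester 12 are treated as catalogue compounds; 1 is otherwise one silylation away from dihydroxyacetone dimer.

## Route

Step 1
Reactants: 1 1,3-bis(tert-butyldimethylsilyloxy)propan-2-one; 2 ethynylmagnesium bromide
Product: 3 1-(tert-butyldimethylsilyloxy)-2-[(tert-butyldimethylsilyloxy)methyl]but-3-yn-2-ol
Conditions: HC≡CMgBr, THF, −78 → 0 °C; aq. NH4Cl
Reagents that add atoms: none
Why: Grignard 1,2-addition of an acetylide to a ketone; the two arms are identical, so no stereocentre forms.

Step 2
Reactants: 3 propargylic alcohol
Product: 4 trimethylsilyl ether of 3, HC≡C–C(OSiMe3)(CH2OTBS)2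
Conditions: Me3SiCl, imidazole, DMF, rt
Reagents that add atoms: chlorotrimethylsilane, C[Si](C)(C)Cl
Why: Imidazole-promoted silylation of a tertiary alcohol; the hydroxyl must be masked because protic groups protonate bis-allyl nickel intermediates, and Me3Si can later be removed without touching the primary TBS ethers.

Step 3
Reactants: 4 silylated alkyne; 5 isoprene (two molecules are incorporated)
Product: 6 11-(trimethylsilyloxy)-12,13-bis(TBS-oxy)germacra-1(10)E,4Z,7E-triene (C7=C8 ring-cis)
Conditions: Ni(cod)2 (10 mol %), PPh3 (10 mol %), isoprene (10 equiv), toluene, 40 °C, 4 added over 10 h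
Reagents that add atoms: none
Why: Proposed new method: zerovalent nickel should couple two isoprenes oxidatively at C2–C3 to a bis-allyl nickel chain, the alkyne should insert into the allyl–nickel bond at C9 through its unhindered terminus C8, and reductive elimination between the C7 alkenyl and the C6 allyl terminus should close the ring; the closest known reaction type is the Ni(cod)2/phosphine cotrimerisation of two butadienes with one alkyne to cis,cis,trans-cyclodeca-1,4,7-trienes. The ten-membered ring closes by C(sp2)–C(sp3) reductive elimination from an eleven-membered alkenyl(allyl)nickel metallacycle, not by cyclisation of a free chain, so no dilution is needed. No stereocentre is formed; the step must deliver head-to-tail diene linkage, the carbinol branch on C7 next to C6, E at C1=C10 and Z at C4=C5. Head-to-tail linkage is the mode of nickel-catalysed isoprene dimerisation that leads to 1,5-dimethylcycloocta-1,5-diene, the main cyclodimer. The 1,1-disubstituted allyl end (C4–C6) should bind η1 through C6 and hold a Z C4=C5 bond, while the 2-methylallyl end (C9–C10–C1) stays η3 with its chain syn and gives E at C1=C10, the one-cis/one-trans pattern of the parent reaction. The fully substituted propargylic carbon should steer C–C bond formation to the alkyne CH and leave nickel on C7, and the silyl ethers remove the protic groups that would lead to linear dimers. Slow addition of 4 into excess isoprene should suppress alkyne cyclotrimerisation.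

Step 4
Reactants: 6 triene trimethylsilyl ether
Product: 7 12,13-bis(TBS-oxy)germacra-1(10)E,4Z,7E-trien-11-ol
Conditions: K2CO3 (cat.), MeOH, 0 °C → rt
Reagents that add atoms: none
Why: Base-catalysed methanolysis cleaves the labile trimethylsilyl ether and leaves the primary TBS ethers; no stereocentre is involved.

Step 5
Reactants: 7 tertiary allylic alcohol
Product: 8 rac-(7R*,8S*)-7,8-epoxy-12,13-bis(TBS-oxy)germacra-1(10)E,4Z-dien-11-ol (cis-epoxide)
Conditions: VO(acac)2 (5 mol %), t-BuOOH (1.5 equiv), CH2Cl2, 0 °C
Reagents that add atoms: tert-butyl hydroperoxide, CC(C)(C)OO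
Why: Vanadium-catalysed hydroxyl-directed epoxidation (Sharpless–Michaelson); only the allylic C7=C8 bond is within reach of the vanadate ester, the other two trisubstituted olefins are remote, and the racemic stereocentres are erased in steps 6–7.

Step 6
Reactants: 8 epoxy alcohol
Product: 9 rac-12,13-bis(TBS-oxy)germacra-1(10)E,4Z,6E-triene-8,11-diol (C6=C7 ring-cis)
Conditions: Et2Al(tmp) (from Et2AlCl and Li(tmp), 4 equiv), toluene, 0 °C; aq. Rochelle salt
Reagents that add atoms: none
Why: Yamamoto isomerisation of an epoxide to an allylic alcohol with a diethylaluminium amide; syn-elimination breaks the C–O bond at the more substituted C7, where the only β-hydrogens are the allylic ones on C6, so oxygen stays on C8. A Payne shift of the epoxide toward C11 would converge on the same diol, and the geometry of the new C6=C7 bond is of no consequence because step 11 consumes it.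

Step 7
Reactants: 9 diol
Product: 10 11-hydroxy-12,13-bis(TBS-oxy)germacra-1(10)E,4Z,6Z-trien-8-one
Conditions: MnO2 (20 equiv), CH2Cl2, rt
Reagents that add atoms: none
Why: MnO2 oxidises the secondary allylic alcohol and cannot oxidise the tertiary one; this removes the racemic C8 centre and gives an achiral ketone for the enantioselective reduction.

Step 8
Reactants: 10 dienone
Product: 11 (8S)-12,13-bis(TBS-oxy)germacra-1(10)E,4Z,6E-triene-8,11-diol
Conditions: (R)-2-methyl-CBS-oxazaborolidine (0.3 equiv), catecholborane (2.5 equiv), toluene, −78 °C; MeOH, pH 7 buffer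
Reagents that add atoms: none
Why: Corey–Bakshi–Shibata reduction; the ketone lies between a methylene (C9, small) and the fully substituted alkenyl carbon C7 (large), so the (R)-catalyst should give the 8S alcohol. Catecholborane is chosen because a borylated tertiary hydroxyl then carries no hydride for an undirected intramolecular delivery.

Step 9
Reactants: 12 methyl (2S)-2-methyloxirane-2-carboxylate
Product: 13 (2S)-2-methyloxirane-2-carboxylic acid
Conditions: LiOH·H2O, THF/H2O, 0 °C; NaHSO4 to pH 3, EtOAc extraction, used at once
Reagents that add atoms: lithium hydroxide, [Li+].[OH-]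
Why: Saponification of a methyl ester; the quaternary stereocentre cannot epimerise and the electron-poor epoxide survives cold hydroxide and brief mild acid.

Step 10
Reactants: 11 (8S)-diol; 13 (2S)-epoxy acid
Product: 14 (8S)-11-hydroxy-12,13-bis(TBS-oxy)germacra-1(10)E,4Z,6E-trien-8-yl (2S)-2-methyloxirane-2-carboxylate
Conditions: 2-methyl-6-nitrobenzoic anhydride, DMAP, Et3N, CH2Cl2, rt
Reagents that add atoms: none
Why: Shiina esterification through a mixed anhydride and DMAP acyl transfer; the secondary C8 hydroxyl reacts and the hindered tertiary C11 hydroxyl does not, and the acyl group then protects O8 for the rest of the route.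

Step 11
Reactants: 14 tertiary dienyl carbinol
Product: 15 (8S)-6-oxo-12,13-bis(TBS-oxy)germacra-1(10)E,4Z,7(11)-trien-8-yl (2S)-2-methyloxirane-2-carboxylate
Conditions: pyridinium chlorochromate (C5H5NH[CrO3Cl], 3 equiv), 4 Å MS, CH2Cl2, rt
Reagents that add atoms: none
Why: Babler–Dauben oxidative transposition; the chromate ester of the tertiary allylic alcohol shifts [3,3] to C6 and is oxidised there to the ketone, which drains every reversible isomer (including a shift on to C4) into 15. The tetrasubstituted C7=C11 bond has no geometry because both C11 arms are the same, and C8 is untouched.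

Step 12
Reactants: 15 cross-conjugated dienone
Product: 16 (6R,8S)-6-hydroxy-12,13-bis(TBS-oxy)germacra-1(10)E,4Z,7(11)-trien-8-yl (2S)-2-methyloxirane-2-carboxylate
Conditions: (S)-2-methyl-CBS-oxazaborolidine (1.0 equiv), catecholborane, toluene, −78 → −40 °C; MeOH, pH 7 buffer
Reagents that add atoms: none
Why: Corey–Bakshi–Shibata 1,2-reduction; the tetrasubstituted alkenyl carbon C7 with its C8 ester is the large group and the CH= of the cis-alkenyl side (C5) the small one, so the (S)-catalyst should give 6R, syn to O8. Ester and epoxide are inert to catecholborane at this temperature.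

Step 13
Reactants: 16 bis-silyl ether
Product: 17 (6R,8S)-6,12,13-trihydroxygermacra-1(10)E,4Z,7(11)-trien-8-yl (2S)-2-methyloxirane-2-carboxylate
Conditions: Bu4NF, AcOH (1:1), THF, 0 °C → rt
Reagents that add atoms: none
Why: Buffered fluoride cleaves the two primary TBS ethers; the near-neutral medium spares the doubly allylic alcohol, the ester (no free alkoxide for acyl migration) and the epoxide.

Step 14
Reactants: 17 triol
Product: 19 (6R,8S)-13-hydroxy-8-[(2S)-2-methyloxirane-2-carbonyloxy]germacra-1(10)E,4Z,7(11)-trien-12,6-olide, via C12 lactol 18 (not isolated)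
Conditions: TEMPO (0.2 equiv), PhI(OAc)2 (2.1 equiv), CH2Cl2, 0 °C → rt
Reagents that add atoms: none
Why: Oxoammonium oxidative lactonisation; a primary allylic alcohol is oxidised to the aldehyde, the one cis to the C6 hydroxyl closes to lactol 18 and is oxidised on to the butenolide, and the secondary C6 alcohol is not attacked. Geometry alone decides which arm becomes C12; the C13 hydroxymethyl sits beside the bulky C8 ester and should react more slowly with the hindrance-sensitive oxidant, which is limited to two equivalents.

Step 15
Reactants: 19 hydroxy lactone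
Product: 20 (6R,8S)-13-acetoxy-8-[(2S)-2-methyloxirane-2-carbonyloxy]germacra-1(10)E,4Z,7(11)-trien-12,6-olide
Conditions: Ac2O, pyridine, CH2Cl2, 0 °C
Reagents that add atoms: acetic anhydride, CC(=O)OC(C)=O
Why: Acetylation of the only free hydroxyl; pyridine is too weak a base to remove H-6 of the butenolide, so the new allylic acetate is not eliminated.

Step 16
Reactants: 20 diene lactone
Product: 22 (1R,4R,5S,6S,8S,10R)-13-acetoxy-1,10:4,5-diepoxy-8-[(2S)-2-methyloxirane-2-carbonyloxy]germacr-7(11)-en-12,6-olide (target), via 1(10)-monoepoxide 21 (not isolated)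
Conditions: dimethyldioxirane (3 equiv, acetone solution), CH2Cl2, −20 → 0 °C
Reagents that add atoms: dimethyldioxirane, CC1(C)OO1
Why: Electrophilic epoxidation under neutral conditions; the two trisubstituted ring olefins react (C1=C10 first, since it has no allylic oxygen) and the electron-poor butenolide olefin does not. Each ring olefin stands roughly perpendicular to the mean ring plane, so only its outer face is open; attack on the conformer with C14 and C15 on the face of H-6 and H-8, the arrangement usual for germacranolides, should give the 1R,10R and 4R,5S epoxides.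

## Compound list

1 | 1,3-bis(tert-butyldimethylsilyloxy)propan-2-one | CC(C)(C)[Si](C)(C)OCC(=O)CO[Si](C)(C)C(C)(C)C | starting material
2 | ethynylmagnesium bromide | C#C[Mg]Br | starting material
3 | 1-(tert-butyldimethylsilyloxy)-2-[(tert-butyldimethylsilyloxy)methyl]but-3-yn-2-ol | C#CC(O)(CO[Si](C)(C)C(C)(C)C)CO[Si](C)(C)C(C)(C)C | intermediate
4 | trimethylsilyl ether of 3 | C#CC(O[Si](C)(C)C)(CO[Si](C)(C)C(C)(C)C)CO[Si](C)(C)C(C)(C)C | intermediate
5 | isoprene | CC(=C)C=C | starting material
6 | 11-(trimethylsilyloxy)-12,13-bis(TBS-oxy)germacra-1(10)E,4Z,7E-triene | C[Si](C)(C)OC(CO[Si](C)(C)C(C)(C)C)(CO[Si](C)(C)C(C)(C)C)/C1=C/C/C(C)=C/CC/C(C)=C\C1 | intermediate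
7 | 12,13-bis(TBS-oxy)germacra-1(10)E,4Z,7E-trien-11-ol | OC(CO[Si](C)(C)C(C)(C)C)(CO[Si](C)(C)C(C)(C)C)/C1=C/C/C(C)=C/CC/C(C)=C\C1 | intermediate
8 | rac-(7R*,8S*)-7,8-epoxy-12,13-bis(TBS-oxy)germacra-1(10)E,4Z-dien-11-ol (one enantiomer drawn) | OC(CO[Si](C)(C)C(C)(C)C)(CO[Si](C)(C)C(C)(C)C)[C@@]12C/C=C(C)\CC/C=C(C)/C[C@@H]1O2 | intermediate
9 | rac-12,13-bis(TBS-oxy)germacra-1(10)E,4Z,6E-triene-8,11-diol | OC(CO[Si](C)(C)C(C)(C)C)(CO[Si](C)(C)C(C)(C)C)/C1=C/C=C(C)\CC/C=C(C)/CC1O | intermediate
10 | 11-hydroxy-12,13-bis(TBS-oxy)germacra-1(10)E,4Z,6Z-trien-8-one | OC(CO[Si](C)(C)C(C)(C)C)(CO[Si](C)(C)C(C)(C)C)/C1=C/C=C(C)\CC/C=C(C)/CC1=O | intermediate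
11 | (8S)-12,13-bis(TBS-oxy)germacra-1(10)E,4Z,6E-triene-8,11-diol | OC(CO[Si](C)(C)C(C)(C)C)(CO[Si](C)(C)C(C)(C)C)/C1=C/C=C(C)\CC/C=C(C)/C[C@@H]1O | intermediate
12 | methyl (2S)-2-methyloxirane-2-carboxylate | COC(=O)[C@]1(C)CO1 | starting material
13 | (2S)-2-methyloxirane-2-carboxylic acid | OC(=O)[C@]1(C)CO1 | intermediate
14 | (8S)-11-hydroxy-12,13-bis(TBS-oxy)germacra-1(10)E,4Z,6E-trien-8-yl (2S)-2-methyloxirane-2-carboxylate | OC(CO[Si](C)(C)C(C)(C)C)(CO[Si](C)(C)C(C)(C)C)/C1=C/C=C(C)\CC/C=C(C)/C[C@@H]1OC(=O)[C@]2(C)CO2 | intermediate
15 | (8S)-6-oxo-12,13-bis(TBS-oxy)germacra-1(10)E,4Z,7(11)-trien-8-yl (2S)-2-methyloxirane-2-carboxylate | CC(C)(C)[Si](C)(C)OCC(CO[Si](C)(C)C(C)(C)C)=C1C(=O)/C=C(C)\CC/C=C(C)/C[C@@H]1OC(=O)[C@]2(C)CO2 | intermediate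
16 | (6R,8S)-6-hydroxy-12,13-bis(TBS-oxy)germacra-1(10)E,4Z,7(11)-trien-8-yl (2S)-2-methyloxirane-2-carboxylate | CC(C)(C)[Si](C)(C)OCC(CO[Si](C)(C)C(C)(C)C)=C1[C@H](O)/C=C(C)\CC/C=C(C)/C[C@@H]1OC(=O)[C@]2(C)CO2 | intermediate
17 | (6R,8S)-6,12,13-trihydroxygermacra-1(10)E,4Z,7(11)-trien-8-yl (2S)-2-methyloxirane-2-carboxylate | OCC(CO)=C1[C@H](O)/C=C(C)\CC/C=C(C)/C[C@@H]1OC(=O)[C@]2(C)CO2 | intermediate
18 | C12 lactol of 17 (6R,8S; both C12 epimers) | OCC1=C2[C@@H](OC(=O)[C@]3(C)CO3)C/C(C)=C/CC/C(C)=C\[C@H]2OC1O | intermediate (not isolated)
19 | (6R,8S)-13-hydroxy-8-[(2S)-2-methyloxirane-2-carbonyloxy]germacra-1(10)E,4Z,7(11)-trien-12,6-olide | OCC1=C2[C@@H](OC(=O)[C@]3(C)CO3)C/C(C)=C/CC/C(C)=C\[C@H]2OC1=O | intermediate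
20 | (6R,8S)-13-acetoxy-8-[(2S)-2-methyloxirane-2-carbonyloxy]germacra-1(10)E,4Z,7(11)-trien-12,6-olide | CC(=O)OCC1=C2[C@@H](OC(=O)[C@]3(C)CO3)C/C(C)=C/CC/C(C)=C\[C@H]2OC1=O | intermediate
21 | (1R,6R,8S,10R)-13-acetoxy-1,10-epoxy-8-[(2S)-2-methyloxirane-2-carbonyloxy]germacra-4Z,7(11)-dien-12,6-olide | CC(=O)OCC1=C2[C@@H](OC(=O)[C@]3(C)CO3)C[C@@]3(C)O[C@@H]3CC/C(C)=C\[C@H]2OC1=O | intermediate (not isolated)
22 | (1R,4R,5S,6S,8S,10R)-13-acetoxy-1,10:4,5-diepoxy-8-[(2S)-2-methyloxirane-2-carbonyloxy]germacr-7(11)-en-12,6-olide | CC(=O)OCC1=C2[C@@H](OC(=O)[C@]3(C)CO3)C[C@@]3(C)O[C@@H]3CC[C@@]3(C)O[C@H]3[C@H]2OC1=O | target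

## Step count and least certain steps

Total: 16 steps. Longest linear sequence: 15 steps (steps 1–8 and 10–16); step 9 prepares the acid.

**Step 3 (key step).** The most likely failure is loss of regiocontrol: the alkyne may insert the other way round, the dienes may link tail to tail, the E/Z pattern may not form, and the alkyne may trimerise. Only the steric difference between the two allyl ends and the bulk of the propargylic carbon steer these choices. The fallback uses known chemistry, sets out from 3 and returns at 7. Neryl acetate F1 is oxidised at its E-methyl group (SeO2, t-BuOOH) to (2Z,6E)-8-hydroxy-3,7-dimethylocta-2,6-dien-1-yl acetate F2, which CBr4/PPh3 converts into (2Z,6E)-8-bromo-3,7-dimethylocta-2,6-dien-1-yl acetate F3. CuI (monovalent copper) with K2CO3 and NaI in DMF couples the terminal alkyne of 3 with F3 to the skipped enyne acetate F4, forming C8–C9. Hydroxyl-directed trans-hydrostannation ([Cp*RuCl]4, Bu3SnH) places tin on C7 and gives the alkenylstannane F5. An intramolecular Stille coupling with the allylic acetate (Pd2(dba)3, zerovalent palladium, LiCl, DMF, high dilution) forms C6–C7 and gives 7; the trans addition fixes the ring-cis C7=C8 bond, and the 1,1-disubstituted allyl terminus resists loss of its Z geometry.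

**Step 16.** Poor facial selectivity is the risk, above all at C4=C5. If the ring reacts through the conformer that turns C15 to the face of O6, outer-face attack gives the 4,5-epimeric epoxide. The fallback sets out from 21, now isolated after one equivalent of dimethyldioxirane, and returns at 22. NBS in aqueous THF gives the bromohydrin F6 (bromine on C5 from the outer face, hydroxyl on C4 from the inner face), and Ag2O (monovalent silver) closes it to the epoxide on the face opposite to that reached by direct epoxidation.

**Step 14.** Over-oxidation of the C13 hydroxymethyl group is the risk, because both primary allylic alcohols are similar and only sterics and the lactol drain favour C12. The fallback sets out from 17 and returns at 19. Excess TEMPO/PhI(OAc)2 gives the 13-oxo lactone F7 on purpose, and NaBH(OAc)3 in benzene/AcOH reduces the aldehyde without base, which would epimerise C6.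

**Step 12.** Poor reagent control is the risk, because both groups on the ketone are alkenyl and the existing C8 centre may be mismatched with the catalyst. The fallback sets out from 15 and returns at 16. Luche reduction (NaBH4, CeCl3·7H2O, MeOH, −78 °C) uses substrate control; if it gives the 6S alcohol F8, a Mitsunobu reaction with chloroacetic acid (DIAD, PPh3) inverts C6 to the (6R)-chloroacetate F9, which thiourea/NaHCO3 cleaves selectively to 16.

**Step 11.** A slow [3,3] shift at the hindered tertiary chromate, with ionisation and elimination taking over, is the risk. The fallback sets out from 14 and returns at 15. Catalytic Ph3SiOReO3 (heptavalent rhenium) in Et2O at 0 °C transposes the hydroxyl to the C6 epimeric alcohols F10, and MnO2 oxidises them to 15.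

## Further compounds

F1 | step 3 | neryl acetate | CC(C)=CCC/C(C)=C\COC(C)=O
F2 | step 3 | (2Z,6E)-8-hydroxy-3,7-dimethylocta-2,6-dien-1-yl acetate | OC/C(C)=C/CC/C(C)=C\COC(C)=O
F3 | step 3 | (2Z,6E)-8-bromo-3,7-dimethylocta-2,6-dien-1-yl acetate | BrC/C(C)=C/CC/C(C)=C\COC(C)=O
F4 | step 3 | skipped enyne acetate (C8–C9 formed; C11 hydroxyl free) | CC(=O)OC/C=C(C)\CC/C=C(C)/CC#CC(O)(CO[Si](C)(C)C(C)(C)C)CO[Si](C)(C)C(C)(C)C
F5 | step 3 | C7 tributylstannyl alkene from trans-hydrostannation of F4 | CC(=O)OC/C=C(C)\CC/C=C(C)/C/C=C(\[Sn](CCCC)(CCCC)CCCC)C(O)(CO[Si](C)(C)C(C)(C)C)CO[Si](C)(C)C(C)(C)C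
F6 | step 16 | 5-bromo-4-hydroxy bromohydrin of 21 | CC(=O)OCC1=C2[C@@H](OC(=O)[C@]3(C)CO3)C[C@@]3(C)O[C@@H]3CC[C@@](C)(O)[C@H](Br)[C@H]2OC1=O
F7 | step 14 | 13-oxo lactone (aldehyde of 19) | O=CC1=C2[C@@H](OC(=O)[C@]3(C)CO3)C/C(C)=C/CC/C(C)=C\[C@H]2OC1=O
F8 | step 12 | (6S)-epimer of 16 | CC(C)(C)[Si](C)(C)OCC(CO[Si](C)(C)C(C)(C)C)=C1[C@@H](O)/C=C(C)\CC/C=C(C)/C[C@@H]1OC(=O)[C@]2(C)CO2
F9 | step 12 | (6R)-chloroacetate of 16 | CC(C)(C)[Si](C)(C)OCC(CO[Si](C)(C)C(C)(C)C)=C1[C@H](OC(=O)CCl)/C=C(C)\CC/C=C(C)/C[C@@H]1OC(=O)[C@]2(C)CO2
F10 | step 11 | 6-hydroxy compound as a mixture of C6 epimers | CC(C)(C)[Si](C)(C)OCC(CO[Si](C)(C)C(C)(C)C)=C1C(O)/C=C(C)\CC/C=C(C)/C[C@@H]1OC(=O)[C@]2(C)CO2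
A1 | alternative 1 | ten-membered butenolide with cis-4,5-epoxide, C1=C10 olefin and two TBS ethers | CC(C)(C)[Si](C)(C)OCC1=C2[C@@H](O[Si](C)(C)C(C)(C)C)C/C(C)=C/CC[C@@]3(C)O[C@H]3[C@H]2OC1=O
A2 | alternative 2 | ten-membered 1(10)E-ene with C5 trimethylsilyl enol ether | CC(=C)[C@@H]1[C@@H](O[Si](C)(C)C(C)(C)C)C/C(C)=C/CC/C(C)=C(\O[Si](C)(C)C)[C@H]1OCc2ccc(OC)cc2
A3 | alternative 3 | 1(10)E,4Z-germacradien-12,6-olide 8,13-bis(TBS) ether | CC(C)(C)[Si](C)(C)OCC1=C2[C@@H](O[Si](C)(C)C(C)(C)C)C/C(C)=C/CC/C(C)=C\[C@H]2OC1=O
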